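**Retrosynthetic overview**
1. The target (erythro, 7S,8R) comes from a tris-silyl ether by fluoride cleavage; its 3-hydroxypropyl chain comes from an allyl group by anti-Markovnikov hydration.
2. Key disconnection: C1 of the guaiacyl ring (the ring carbon para to the glycerol ether oxygen) to the benzylic carbinol carbon C7, made by a reductive Ni/Cr union of an aryl iodide carbon with an aldehyde carbon, both electrophilic. The enabling feature is that C7 is a secondary carbinol next to C8, whose ether oxygen to the 2,6-dimethoxyphenyl ring steers the incoming aryl group to the Felkin face and so gives the 7,8-erythro relationship; C1 has no ortho substituent and is the iodine position of 4-iodoguaiacol.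
3. Aldehyde half: an (R)-2-aryloxy-3-silyloxypropanal from methyl (S)-glycerate by Mitsunobu inversion with 4-allyl-2,6-dimethoxyphenol, then partial reduction.
4. Iodide half: Mitsunobu etherification of 4-iodo-2-methoxyphenol with 1,3-di-O-TBS-glycerol.
5. No ring is built: both benzene rings are bought as phenols. The chain is assembled C8–O first (step 4), then C1–C7 (step 6).

Key step: step 6

Remark: methyl (S)-glycerate and 4-iodo-2-methoxyphenol are taken as catalogue chemicals. C7, C8 and C9 denote the carbinol carbon, the aryloxy-bearing carbon and the CH2OH carbon of the propane chain.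

**Route**

Step 1
Reactants: 1 glycerol
Product: 2 1,3-bis(tert-butyldimethylsilyloxy)propan-2-ol
Conditions: TBSCl (2.05 equiv), imidazole, CH2Cl2/DMF, 0 °C to rt
Reagents that add atoms: tert-butyldimethylsilyl chloride, CC(C)(C)[Si](C)(C)Cl
Why: Selective silyl ether formation, because the two primary hydroxyls react much faster with the bulky silyl chloride than the secondary one; no stereocentre is involved.

Step 2
Reactants: 2 1,3-bis(tert-butyldimethylsilyloxy)propan-2-ol; 3 4-iodo-2-methoxyphenol
Product: 4 4-iodo-1-{[1,3-bis(tert-butyldimethylsilyloxy)propan-2-yl]oxy}-2-methoxybenzene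
Conditions: PPh3, DIAD, THF, 0 °C to 40 °C
Reagents that add atoms: none
Why: Mitsunobu etherification of an acidic phenol with a secondary alcohol whose carbinol carbon is not stereogenic, so the inversion has no consequence; the aryl iodide is inert.

Step 3
Reactants: 5 methyl (S)-2,3-dihydroxypropanoate (methyl (S)-glycerate)
Product: 6 methyl (S)-3-(tert-butyldiphenylsilyloxy)-2-hydroxypropanoate
Conditions: TBDPSCl (1.05 equiv), imidazole, CH2Cl2, 0 °C
Reagents that add atoms: tert-butyldiphenylsilyl chloride, CC(C)(C)[Si](Cl)(c1ccccc1)c1ccccc1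
Why: Selective silylation of the primary hydroxyl by the bulky silyl chloride; the C2 stereocentre is not touched.

Step 4
Reactants: 6 methyl (S)-3-(tert-butyldiphenylsilyloxy)-2-hydroxypropanoate; 7 4-allyl-2,6-dimethoxyphenol
Product: 8 methyl (R)-2-(4-allyl-2,6-dimethoxyphenoxy)-3-(tert-butyldiphenylsilyloxy)propanoate
Conditions: PPh3, DIAD, toluene/THF, 0 °C to rt
Reagents that add atoms: none
Why: Mitsunobu reaction in which the phenoxide displaces the alkoxyphosphonium group at the activated α-carbon of the ester by SN2 with inversion (S to R), which sets C8 of the target.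

Step 5
Reactants: 8 methyl (R)-2-(4-allyl-2,6-dimethoxyphenoxy)-3-(tert-butyldiphenylsilyloxy)propanoate
Product: 9 (R)-2-(4-allyl-2,6-dimethoxyphenoxy)-3-(tert-butyldiphenylsilyloxy)propanal
Conditions: DIBAL-H (1.1 equiv), CH2Cl2, −78 °C; MeOH quench, aq. Rochelle salt; used crude at once
Reagents that add atoms: none
Why: Partial DIBAL-H reduction of an α-oxygenated methyl ester stops at the chelated aluminium hemiacetal at −78 °C and releases the aldehyde on hydrolysis; no base is present, so C8 should keep its configuration.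

Step 6
Reactants: 4 4-iodo-1-{[1,3-bis(tert-butyldimethylsilyloxy)propan-2-yl]oxy}-2-methoxybenzene (1.5 equiv); 9 (R)-2-(4-allyl-2,6-dimethoxyphenoxy)-3-(tert-butyldiphenylsilyloxy)propanal
Product: 11 (1S,2R)-2-(4-allyl-2,6-dimethoxyphenoxy)-1-[4-{[1,3-bis(tert-butyldimethylsilyloxy)propan-2-yl]oxy}-3-methoxyphenyl]-3-(tert-butyldiphenylsilyloxy)propan-1-ol, via arylchromium(III) dichloride 10 (not isolated)
Conditions: CrCl2 (4 equiv), NiCl2 (2 mol%), 4-tert-butylpyridine, degassed DMF/THF, rt; aq. sodium serinate work-up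
Reagents that add atoms: none
Why: Ni(0), formed from NiCl2 by Cr(II), inserts into the C–I bond of 4 and passes the aryl group to Cr(III), and the arylchromium(III) species 10 then adds to the C=O of 9, so that two carbons which are both electrophilic in the flask (the iodine-bearing C1 and the aldehyde carbon C7) are joined under net two-electron reduction by two CrCl2. The closest known reaction type is the Nozaki–Hiyama–Kishi Ni/Cr coupling of aryl iodides with α-oxygenated aldehydes. No ring is closed. The new C7 stereocentre is controlled by C8 through a polar Felkin–Anh (equally Cornforth) transition state in which the C8–O(aryl) bond lies anti to the incoming aryl group, and the DMF-solvated Cr(III) has little tendency to chelate, so the 1,2-anti adduct, that is the erythro (7S,8R) alcohol, should predominate, with the threo epimer removable by chromatography. The step needs facial selectivity, chemoselectivity for the aldehyde over the allyl group and the silyl ethers, and retention of the base-labile C8 centre; these are secured by the α-aryloxy dipole and the bulky non-coordinating TBDPS ether, by the inertness of organochromium(III) reagents toward alkenes and ethers, and by the essentially non-basic medium, which should neither enolise the α-aryloxy aldehyde nor eliminate its β-silyloxy group.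

Step 7
Reactants: 11 (1S,2R)-2-(4-allyl-2,6-dimethoxyphenoxy)-1-[4-{[1,3-bis(tert-butyldimethylsilyloxy)propan-2-yl]oxy}-3-methoxyphenyl]-3-(tert-butyldiphenylsilyloxy)propan-1-ol
Product: 13 (1S,2R)-1-[4-{[1,3-bis(tert-butyldimethylsilyloxy)propan-2-yl]oxy}-3-methoxyphenyl]-3-(tert-butyldiphenylsilyloxy)-2-[4-(3-hydroxypropyl)-2,6-dimethoxyphenoxy]propan-1-ol, via B-alkyl-9-BBN adduct 12 (not isolated)
Conditions: 9-BBN (3 equiv), THF, 0 °C to rt; then 3 M NaOH, 30% H2O2, 0 °C
Reagents that add atoms: hydrogen peroxide, OO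
Why: Hydroboration–oxidation, in which 9-BBN adds anti-Markovnikov to the terminal alkene and the C–B bond is oxidised to the primary alcohol; the silyl ethers tolerate the short alkaline peroxide treatment and any borinate formed at the C7 hydroxyl is hydrolysed there.

Step 8
Reactants: 13 (1S,2R)-1-[4-{[1,3-bis(tert-butyldimethylsilyloxy)propan-2-yl]oxy}-3-methoxyphenyl]-3-(tert-butyldiphenylsilyloxy)-2-[4-(3-hydroxypropyl)-2,6-dimethoxyphenoxy]propan-1-ol
Product: 14 (1S,2R)-1-{4-[(1,3-dihydroxypropan-2-yl)oxy]-3-methoxyphenyl}-2-[4-(3-hydroxypropyl)-2,6-dimethoxyphenoxy]propane-1,3-diol (target)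
Conditions: TBAF (6 equiv), THF, rt; CaCO3/Dowex 50W work-up
Reagents that add atoms: none
Why: Fluoride-mediated cleavage of all three silyl ethers in a non-acidic medium, so the electron-rich benzylic carbinol C7 is not ionised and neither stereocentre is disturbed.

**Compound list**
1 | glycerol | OCC(O)CO | starting material
2 | 1,3-bis(tert-butyldimethylsilyloxy)propan-2-ol | CC(C)(C)[Si](C)(C)OCC(O)CO[Si](C)(C)C(C)(C)C | intermediate
3 | 4-iodo-2-methoxyphenol | COc1cc(I)ccc1O | starting material
4 | 4-iodo-1-{[1,3-bis(tert-butyldimethylsilyloxy)propan-2-yl]oxy}-2-methoxybenzene | COc1cc(I)ccc1OC(CO[Si](C)(C)C(C)(C)C)CO[Si](C)(C)C(C)(C)C | intermediate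
5 | methyl (S)-2,3-dihydroxypropanoate | COC(=O)[C@@H](O)CO | starting material
6 | methyl (S)-3-(tert-butyldiphenylsilyloxy)-2-hydroxypropanoate | COC(=O)[C@@H](O)CO[Si](c1ccccc1)(c1ccccc1)C(C)(C)C | intermediate
7 | 4-allyl-2,6-dimethoxyphenol | C=CCc1cc(OC)c(O)c(OC)c1 | starting material
8 | methyl (R)-2-(4-allyl-2,6-dimethoxyphenoxy)-3-(tert-butyldiphenylsilyloxy)propanoate | COC(=O)[C@@H](CO[Si](c1ccccc1)(c1ccccc1)C(C)(C)C)Oc1c(OC)cc(CC=C)cc1OC | intermediate
9 | (R)-2-(4-allyl-2,6-dimethoxyphenoxy)-3-(tert-butyldiphenylsilyloxy)propanal | O=C[C@@H](CO[Si](c1ccccc1)(c1ccccc1)C(C)(C)C)Oc1c(OC)cc(CC=C)cc1OC | intermediate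
10 | [4-{[1,3-bis(tert-butyldimethylsilyloxy)propan-2-yl]oxy}-3-methoxyphenyl]chromium(III) dichloride (not isolated) | COc1cc([Cr](Cl)Cl)ccc1OC(CO[Si](C)(C)C(C)(C)C)CO[Si](C)(C)C(C)(C)C | intermediate
11 | (1S,2R)-2-(4-allyl-2,6-dimethoxyphenoxy)-1-[4-{[1,3-bis(tert-butyldimethylsilyloxy)propan-2-yl]oxy}-3-methoxyphenyl]-3-(tert-butyldiphenylsilyloxy)propan-1-ol | COc1cc([C@H](O)[C@@H](CO[Si](c2ccccc2)(c2ccccc2)C(C)(C)C)Oc2c(OC)cc(CC=C)cc2OC)ccc1OC(CO[Si](C)(C)C(C)(C)C)CO[Si](C)(C)C(C)(C)C | intermediate
12 | B-alkyl-9-borabicyclo[3.3.1]nonane adduct of 11 at the terminal carbon of the former allyl group (not isolated) | COc1cc([C@H](O)[C@@H](CO[Si](c2ccccc2)(c2ccccc2)C(C)(C)C)Oc2c(OC)cc(CCCB3C4CCCC3CCC4)cc2OC)ccc1OC(CO[Si](C)(C)C(C)(C)C)CO[Si](C)(C)C(C)(C)C | intermediate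
13 | (1S,2R)-1-[4-{[1,3-bis(tert-butyldimethylsilyloxy)propan-2-yl]oxy}-3-methoxyphenyl]-3-(tert-butyldiphenylsilyloxy)-2-[4-(3-hydroxypropyl)-2,6-dimethoxyphenoxy]propan-1-ol | COc1cc([C@H](O)[C@@H](CO[Si](c2ccccc2)(c2ccccc2)C(C)(C)C)Oc2c(OC)cc(CCCO)cc2OC)ccc1OC(CO[Si](C)(C)C(C)(C)C)CO[Si](C)(C)C(C)(C)C | intermediate
14 | (1S,2R)-1-{4-[(1,3-dihydroxypropan-2-yl)oxy]-3-methoxyphenyl}-2-[4-(3-hydroxypropyl)-2,6-dimethoxyphenoxy]propane-1,3-diol | COc1cc([C@H](O)[C@@H](CO)Oc2c(OC)cc(CCCO)cc2OC)ccc1OC(CO)CO | target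

**Summary**
Total step count: 8. Longest linear sequence: 6 steps (steps 3, 4, 5, 6, 7, 8, from methyl (S)-glycerate).

Steps most likely to fail:

Step 6. Oxidative addition of Ni(0) into the electron-rich aryl iodide and transfer to chromium may be slow, so that reductive biaryl homocoupling and pinacol-type reduction of the aldehyde compete. Partial chelation through the 2,6-dimethoxyphenoxy oxygen may also lower the facial selectivity. The fallback sets out from 8 (with 4) and returns at 11. Ester 8 is converted with MeNH(OMe)·HCl/AlMe3 (CH2Cl2, 0 °C) into the Weinreb amide (R)-2-(4-allyl-2,6-dimethoxyphenoxy)-3-(tert-butyldiphenylsilyloxy)-N-methoxy-N-methylpropanamide F1. Iodide 4 is turned by iodine–magnesium exchange (iPrMgCl·LiCl, THF, −15 °C) into the arylmagnesium chloride F2, which acylates F1 at −20 °C to the aryl ketone (R)-2-(4-allyl-2,6-dimethoxyphenoxy)-1-[4-{[1,3-bis(tert-butyldimethylsilyloxy)propan-2-yl]oxy}-3-methoxyphenyl]-3-(tert-butyldiphenylsilyloxy)propan-1-one F3. Chelation-controlled reduction of F3 with Zn(BH4)2 (Et2O, −30 °C), in which zinc bridges the carbonyl and the C8 aryloxy oxygen and hydride enters anti to C9, should give the same erythro alcohol 11.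

Step 5. Over-reduction to the primary alcohol may occur, and the α-aryloxy aldehyde may enolise during quench and work-up, with loss of configurational purity at C8 or β-elimination of the silyloxy group. The fallback sets out from 8 and returns at 9. Ester 8 is reduced completely (LiBH4, THF/MeOH, 0 °C) to the stable, storable alcohol (S)-2-(4-allyl-2,6-dimethoxyphenoxy)-3-(tert-butyldiphenylsilyloxy)propan-1-ol F4. F4 is oxidised immediately before the coupling with Dess–Martin periodinane buffered with NaHCO3 (CH2Cl2, 0 °C) to aldehyde 9.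

Step 4. Attack of the hindered 2,6-dimethoxyphenoxide on the alkoxyphosphonium ion may be slow, so that alkylation of the hydrazide and elimination compete and inversion is incomplete. The fallback sets out from 6 and returns at 8. Alcohol 6 is converted (Tf2O, 2,6-lutidine, CH2Cl2, −78 °C) into methyl (S)-3-(tert-butyldiphenylsilyloxy)-2-(trifluoromethanesulfonyloxy)propanoate F5. F5 is displaced by the potassium phenoxide of 7 (KHMDS, THF/MeCN, −40 to 0 °C) in a direct SN2 reaction with inversion to give 8.

**Further compounds**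
F1 | step 6 | (R)-2-(4-allyl-2,6-dimethoxyphenoxy)-3-(tert-butyldiphenylsilyloxy)-N-methoxy-N-methylpropanamide | CON(C)C(=O)[C@@H](CO[Si](c1ccccc1)(c1ccccc1)C(C)(C)C)Oc1c(OC)cc(CC=C)cc1OC
F2 | step 6 | [4-{[1,3-bis(tert-butyldimethylsilyloxy)propan-2-yl]oxy}-3-methoxyphenyl]magnesium chloride | COc1cc([Mg]Cl)ccc1OC(CO[Si](C)(C)C(C)(C)C)CO[Si](C)(C)C(C)(C)C
F3 | step 6 | (R)-2-(4-allyl-2,6-dimethoxyphenoxy)-1-[4-{[1,3-bis(tert-butyldimethylsilyloxy)propan-2-yl]oxy}-3-methoxyphenyl]-3-(tert-butyldiphenylsilyloxy)propan-1-one | COc1cc(C(=O)[C@@H](CO[Si](c2ccccc2)(c2ccccc2)C(C)(C)C)Oc2c(OC)cc(CC=C)cc2OC)ccc1OC(CO[Si](C)(C)C(C)(C)C)CO[Si](C)(C)C(C)(C)C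
F4 | step 5 | (S)-2-(4-allyl-2,6-dimethoxyphenoxy)-3-(tert-butyldiphenylsilyloxy)propan-1-ol | OC[C@@H](CO[Si](c1ccccc1)(c1ccccc1)C(C)(C)C)Oc1c(OC)cc(CC=C)cc1OC
F5 | step 4 | methyl (S)-3-(tert-butyldiphenylsilyloxy)-2-(trifluoromethanesulfonyloxy)propanoate | COC(=O)[C@@H](OS(=O)(=O)C(F)(F)F)CO[Si](c1ccccc1)(c1ccccc1)C(C)(C)C
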